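**Plan**

1. Atom labels: cyclobutane C1(H)–C5(H)–C6(O)–C10(C14H3); ring A C1–C2–C3–C4(C15)–C5; ring C C6–C7–C8–C9–C10; butenolide C6–O–C12(=O)–C11(C13H2OAc)=C7. The top face of the cyclobutane carries C14 and the C6 oxygen; both five-membered rings hang from the bottom face.
2. Enabling feature: in ring A the tertiary carbinol C4 lies 1,3 to the C2 oxygen through C3H2. That is the array left when a C3 carbenoid beside a C2 carbonyl inserts into the C4–H bond of a secondary silyl ether held cis to it on the cyclobutane (arms on C1 and C5).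
3. Cuts, in retrosynthetic order: the C8 and C2 ester C–O bonds; C3–C4 (ring A, C–H insertion) and C2–C3 (diazomethane); C7=C11 and C12–O (butenolide); the cyclobutane back to a cyclopentanone (Wolff contraction); C6–O; C6–C10, C1–C2 and C2–C5 (Pauson–Khand); C6–C7 (acetylide acylation); C8–C9 (glyoxylate ene).
4. Forward order: acyclic enyne → ring C plus a cyclopentenone in one step → C6 oxygen (epoxidation, reductive opening) → cyclobutane by ring contraction → butenolide → ring A by carbenoid insertion → C2 acetate and C8 tiglate.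
5. Stereochemistry: C8 from the (S)-BINOL/titanium ene reaction; C4 bought as (S)-but-3-yn-2-ol and transferred with retention; a temporary C7 carbinol (catalyst-controlled transfer hydrogenation) relays to C10 in the Pauson–Khand step; C6 by the forced cis ring fusion; C5 and C1 by protonation on the convex face; C2 by exo hydride attack, then Mitsunobu inversion.

Key step: step 23

Remark: "exo" and "endo" mean the convex and concave face of the bicycle in question; compounds 25–27 are epimer mixtures at the phosphonate carbon, which becomes sp2 in step 19.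

**Route**

Step 1
Reactants: 1 ethyl glyoxylate; 2 2-methylpropene
Product: 3 ethyl (S)-2-hydroxy-4-methylpent-4-enoate
Conditions: (S)-BINOL (10 mol %), TiCl2(Oi-Pr)2 (10 mol %), 4 Å MS, CH2Cl2, −30 °C
Reagents that add atoms: none
Why: Catalytic asymmetric carbonyl-ene reaction of a glyoxylate with a 1,1-disubstituted alkene (C8–C9 bond), in which the titanium BINOLate shields one face of the bound aldehyde and the (S) ligand should give the (S) carbinol that becomes C8.

Step 2
Reactants: 3 ethyl (S)-2-hydroxy-4-methylpent-4-enoate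
Product: 4 ethyl (S)-2-(tert-butyldimethylsilyloxy)-4-methylpent-4-enoate
Conditions: TBSCl, imidazole, DMF, rt
Reagents that add atoms: tert-butyldimethylsilyl chloride, CC(C)(C)[Si](C)(C)Cl
Why: Standard silylation of a secondary alcohol, which leaves the C8 centre untouched.

Step 3
Reactants: 4 ethyl (S)-2-(tert-butyldimethylsilyloxy)-4-methylpent-4-enoate
Product: 5 (S)-2-(tert-butyldimethylsilyloxy)-N-methoxy-N,4-dimethylpent-4-enamide
Conditions: MeNH(OMe)·HCl, i-PrMgCl, THF, −20 °C
Reagents that add atoms: N,O-dimethylhydroxylamine hydrochloride, CNOC.Cl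
Why: Aminolysis of the ester by the chloromagnesium amide (Weinreb amide formation) runs cold and without enolising the α-silyloxy ester, so C8 is retained.

Step 4
Reactants: 6 (S)-but-3-yn-2-ol
Product: 7 (S)-3-(tert-butyldimethylsilyloxy)but-1-yne
Conditions: TBSCl, imidazole, CH2Cl2, 0 °C to rt
Reagents that add atoms: tert-butyldimethylsilyl chloride, CC(C)(C)[Si](C)(C)Cl
Why: Silylation of the propargylic alcohol protects the future C4 oxygen in the form that later activates the C4–H bond, with no change at the stereocentre.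

Step 5
Reactants: 7 (S)-3-(tert-butyldimethylsilyloxy)but-1-yne; 5 (S)-2-(tert-butyldimethylsilyloxy)-N-methoxy-N,4-dimethylpent-4-enamide
Product: 9 (4S,8S)-4,8-bis(tert-butyldimethylsilyloxy)-2-methylnon-1-en-6-yn-5-one, via lithium acetylide 8 (not isolated)
Conditions: n-BuLi, THF, −78 °C; then 5, −78 to 0 °C; aq NH4Cl
Reagents that add atoms: none
Why: Weinreb ketone synthesis, in which the acetylide adds once and the chelated tetrahedral adduct collapses only on work-up, forms C6–C7 without over-addition or loss of the C8 and C4 configurations.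

Step 6
Reactants: 9 (4S,8S)-4,8-bis(tert-butyldimethylsilyloxy)-2-methylnon-1-en-6-yn-5-one
Product: 10 (4S,5R,8S)-4,8-bis(tert-butyldimethylsilyloxy)-2-methylnon-1-en-6-yn-5-ol
Conditions: Ru[(S,S)-TsDPEN](p-cymene) (2 mol %), i-PrOH, rt
Reagents that add atoms: none
Why: Noyori asymmetric transfer hydrogenation of an ynone, where the alkynyl group plays the role of the aryl group of an aryl ketone, so the (S,S) catalyst should give the (R) carbinol at C7, anti to the C8 silyloxy group.

Step 7
Reactants: 10 (4S,5R,8S)-4,8-bis(tert-butyldimethylsilyloxy)-2-methylnon-1-en-6-yn-5-ol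
Product: 11 C7 triethylsilyl ether of 10
Conditions: TESCl, imidazole, DMF, 0 °C
Reagents that add atoms: chlorotriethylsilane, CC[Si](Cl)(CC)CC
Why: Silylation gives a bulky propargylic ether for the cyclisation that can later be removed in the presence of the two TBS ethers.

Step 8
Reactants: 11 C7 triethylsilyl ether of 10
Product: 12 diquinane enone (ring C fused to a cyclopentenone: C2 ketone; C5=C6 with the (S)-1-silyloxyethyl arm on C5; angular C14H3 on C10; C7–OTES and C8–OTBS both cis to C14)
Conditions: Co2(CO)8 (20 mol %), tetramethylthiourea (60 mol %), CO (1 atm), toluene, 70 °C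
Reagents that add atoms: carbon monoxide, [C-]#[O+]
Why: Intramolecular Pauson–Khand [2+2+1] cycloaddition forms C6–C10, C1–C2 and C2–C5 with C10 as the only new stereocentre; in the cobaltacycle the propargylic C7 silyloxy group should sit exo to avoid the 1,3-clash with the alkyne substituent, which puts C7–O and, through the anti C7/C8 relationship, C8–O cis to C14.

Step 9
Reactants: 12 diquinane enone
Product: 13 C5–C6 epoxy ketone (epoxide oxygen cis to C14)
Conditions: 30% H2O2, NaOH (0.3 equiv), MeOH, 0 °C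
Reagents that add atoms: hydrogen peroxide, OO
Why: Weitz–Scheffer nucleophilic epoxidation, in which hydroperoxide adds reversibly to C6 and only the cis-fused diquinane can close, so the C6–O bond forms cis to the angular methyl.

Step 10
Reactants: 13 C5–C6 epoxy ketone
Product: 14 aldol (C6–OH cis to C14; H5 cis to C6–OH, arm endo; C2 ketone)
Conditions: SmI2 (2.5 equiv), THF–MeOH, −78 °C
Reagents that add atoms: none
Why: Electron transfer from SmI2 cleaves the C5–O bond next to the ketone (reductive opening of an α,β-epoxy ketone to the aldol), and the samarium enolate should be protonated by methanol at C5 on the convex face, cis to the C6 alkoxide, leaving the arm endo.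

Step 11
Reactants: 14 aldol
Product: 15 C6 trimethylsilyl ether of 14
Conditions: TMSOTf, 2,6-lutidine, CH2Cl2, −78 °C
Reagents that add atoms: trimethylsilyl trifluoromethanesulfonate, C[Si](C)(C)OS(=O)(=O)C(F)(F)F
Why: Silylation of the tertiary aldol hydroxyl blocks retro-aldol cleavage during the enolisation that follows and does not touch the C5 centre.

Step 12
Reactants: 15 C6 trimethylsilyl ether of 14
Product: 18 C1-diazo C2-ketone, via lithium enolate 16 (not isolated), via trifluoroacetyl ketone 17 (not isolated)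
Conditions: LiN(SiMe3)2, THF, −78 °C; CF3CO2CH2CF3; aq NH4Cl; then MsN3, Et3N, H2O, MeCN, rt
Reagents that add atoms: methanesulfonyl azide, CS(=O)(=O)N=[N+]=[N-]
Why: Kinetic enolisation occurs at the only α-methylene (C1) and not at the congested C5 methine, C-trifluoroacetylation activates that carbon, and the sulfonyl azide then effects deacylative (Regitz-type) diazo transfer, so C5 is untouched.

Step 13
Reactants: 18 C1-diazo C2-ketone
Product: 20 cyclobutane benzyl ester (cyclobutane C1–C5–C6–C10 on ring C; C1–CO2Bn and the C5 arm cis on the bottom face; H1, H5, C14 and C6–OTMS on top), via ketene 19 (not isolated)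
Conditions: hν (>300 nm), BnOH (10 equiv), THF, 0 °C
Reagents that add atoms: benzyl alcohol, OCc1ccccc1
Why: Photochemical Wolff rearrangement, in which loss of N2 with a 1,2-shift of C5 (retention) contracts the ring to a cyclobutyl ketene that benzyl alcohol traps, and the enol should be protonated at C1 on the top face, away from the C5 arm and ring C, which puts the ester cis to that arm.

Step 14
Reactants: 20 cyclobutane benzyl ester
Product: 21 C6,C7-diol
Conditions: HF·pyridine, pyridine, THF, 0 °C
Reagents that add atoms: none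
Why: Buffered fluoride desilylation removes the labile trimethylsilyl and triethylsilyl ethers and leaves the two secondary TBS ethers and the benzyl ester.

Step 15
Reactants: 21 C6,C7-diol
Product: 22 α-ketol (C6–OH, C7 ketone)
Conditions: Dess–Martin periodinane, pyridine, CH2Cl2, 0 °C to rt
Reagents that add atoms: none
Why: Dess–Martin oxidation takes the secondary C7 alcohol to the ketone beside the unoxidisable tertiary C6 alcohol, under buffered conditions that should not trigger α-ketol rearrangement of the cyclobutanol.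

Step 16
Reactants: 23 tert-butyl 2-(diethoxyphosphoryl)acetate
Product: 25 tert-butyl 3-(benzyloxy)-2-(diethoxyphosphoryl)propanoate, via sodium phosphonate 24 (not isolated)
Conditions: NaH, THF, 0 °C; then BnOCH2Cl, 0 °C to rt
Reagents that add atoms: benzyl chloromethyl ether, ClCOCc1ccccc1
Why: C-alkylation of the stabilised phosphonoacetate carbanion by SN2 on a reactive chloromethyl ether installs the future C13 as a benzyl ether.

Step 17
Reactants: 25 tert-butyl 3-(benzyloxy)-2-(diethoxyphosphoryl)propanoate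
Product: 26 3-(benzyloxy)-2-(diethoxyphosphoryl)propanoic acid
Conditions: CF3CO2H, CH2Cl2, rt
Reagents that add atoms: none
Why: Acidolysis of the tert-butyl ester (loss of isobutene) frees the acid while the benzyl ether and the phosphonate are stable.

Step 18
Reactants: 22 α-ketol; 26 3-(benzyloxy)-2-(diethoxyphosphoryl)propanoic acid
Product: 27 C6 ester of 22 with acid 26
Conditions: DCC, DMAP (10 mol %), CH2Cl2, rt
Reagents that add atoms: none
Why: Carbodiimide (Steglich-type) esterification, in which α-phosphono acids acylate hindered tertiary alcohols through a ketene-like activated species, also caps the hydroxyl and so shuts off the α-ketol rearrangement.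

Step 19
Reactants: 27 C6 ester of 22 with acid 26
Product: 28 butenolide (C6–O–C12(=O)–C11(C13H2OBn)=C7) with C1–CO2Bn, C8–OTBS and the C5 arm
Conditions: K2CO3, 18-crown-6, toluene, rt to 50 °C
Reagents that add atoms: none
Why: Intramolecular Horner–Wadsworth–Emmons olefination of the C7 ketone closes the butenolide, and should C8 equilibrate through the ketone enol the exo silyloxy group (cis to C14) is the favoured epimer because the endo face is filled by the C1 and C5 arms.

Step 20
Reactants: 28 butenolide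
Product: 29 C13-hydroxy C2-carboxylic acid
Conditions: H2 (1 atm), Pd/C, EtOAc, rt
Reagents that add atoms: none
Why: Hydrogenolysis removes the benzyl ester and the benzyl ether under neutral conditions that cannot epimerise C1, while the tetrasubstituted, electron-poor butenolide alkene should be too hindered to be reduced.

Step 21
Reactants: 29 C13-hydroxy C2-carboxylic acid
Product: 30 C13-acetoxy C2-carboxylic acid
Conditions: Ac2O, pyridine, DMAP (5 mol %), CH2Cl2, 0 °C; then H2O, THF
Reagents that add atoms: acetic anhydride, CC(=O)OC(C)=O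
Why: Acetylation of the primary allylic alcohol, with the transient mixed anhydride at the C2 carboxyl hydrolysed back to the acid in the aqueous quench.

Step 22
Reactants: 30 C13-acetoxy C2-carboxylic acid
Product: 32 C1 diazoacetyl compound (C2 ketone, C3 diazo; C5 (S)-1-silyloxyethyl; C8–OTBS; C13–OAc), via acid chloride 31 (not isolated)
Conditions: Me2C=C(Cl)NMe2, CH2Cl2, 0 °C; then CH2N2, Et2O, 0 °C
Reagents that add atoms: diazomethane, C=[N+]=[N-]
Why: Acylation of diazomethane by an acid chloride (the first stage of the Arndt–Eistert sequence) forms C2–C3, and the neutral chloroenamine makes the acid chloride without free acid, sparing the silyl ethers and the C1 configuration.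

Step 23
Reactants: 32 C1 diazoacetyl compound
Product: 33 tetracyclic C2 ketone (ring A closed; C4 with OTBS exo and C15 endo)
Conditions: Rh2(OAc)4 (1 mol %), CH2Cl2, rt, slow addition of 32
Reagents that add atoms: none
Why: Loss of N2 from 32 at Rh2(OAc)4 gives an electrophilic rhodium carbenoid at C3 that inserts into the C4–H bond through a concerted three-centre transition state, forming C3–C4. The closest known reaction is the dirhodium-catalysed 1,5 C–H insertion of α-diazoketones into C–H bonds next to an ether oxygen, which gives cyclopentanones. Ring A closes in the five-membered (1,5) mode, and because the two arms are cis on the cyclobutane only the cis-fused bicyclo[3.2.0]heptanone can form. The new quaternary centre C4 is fixed by retention at the inserting C–H bond, so the (S) carbinol bought as but-3-yn-2-ol ends with oxygen exo and the smaller C15 pointing into the fold towards ring C. The step needs C4–H to win over the other 1,5 C–H bonds (C9–H2, C14–H3) and over the butenolide: C4–H is tertiary and activated by the silyloxy oxygen, C9–H2 is deactivated by the adjacent C8–O, C14–H3 is primary, the alkene is tetrasubstituted and electron-poor, and the lactone oxygen lies on the opposite face of the cyclobutane.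

Step 24
Reactants: 33 tetracyclic C2 ketone
Product: 34 C2 endo alcohol
Conditions: NaBH4, MeOH, −40 °C
Reagents that add atoms: none
Why: Borohydride reduction of the ketone, far faster than attack on the hindered butenolide or the esters at this temperature, should occur from the exo face of ring A because the endo face is walled off by the cyclobutane and ring C, giving the endo alcohol.

Step 25
Reactants: 34 C2 endo alcohol
Product: 35 C2 exo acetate
Conditions: AcOH, PPh3, DIAD, toluene, 0 °C to rt
Reagents that add atoms: acetic acid, CC(=O)O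
Why: Mitsunobu esterification, in which acetate displaces the oxyphosphonium group by SN2 from the open exo face, inverts C2 to the configuration of the target.

Step 26
Reactants: 35 C2 exo acetate
Product: 36 C4,C8-diol (C2 and C13 acetates kept)
Conditions: HF·pyridine, THF, rt
Reagents that add atoms: none
Why: Acidic fluoride desilylation cleaves the secondary C8 and the tertiary C4 TBS ethers under conditions that the acetates and the butenolide tolerate.

Step 27
Reactants: 36 C4,C8-diol
Product: 37 CNP0210373.1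
Conditions: tigloyl chloride, pyridine, DMAP (10 mol %), CH2Cl2, 0 °C
Reagents that add atoms: (E)-2-methylbut-2-enoyl chloride (tigloyl chloride), C/C=C(\C)C(Cl)=O
Why: Acylation of the secondary C8 alcohol by the acid chloride under nucleophilic catalysis, with the tertiary C4 alcohol unreactive and the (E) tiglate geometry being the stable one.

**Compound list**

1 | ethyl glyoxylate | CCOC(=O)C=O | starting material
2 | 2-methylpropene | CC(C)=C | starting material
3 | ethyl (S)-2-hydroxy-4-methylpent-4-enoate | CCOC(=O)[C@@H](O)CC(C)=C | intermediate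
4 | ethyl (S)-2-(tert-butyldimethylsilyloxy)-4-methylpent-4-enoate | CCOC(=O)[C@@H](O[Si](C)(C)C(C)(C)C)CC(C)=C | intermediate
5 | (S)-2-(tert-butyldimethylsilyloxy)-N-methoxy-N,4-dimethylpent-4-enamide | CON(C)C(=O)[C@@H](O[Si](C)(C)C(C)(C)C)CC(C)=C | intermediate
6 | (S)-but-3-yn-2-ol | C#C[C@H](C)O | starting material
7 | (S)-3-(tert-butyldimethylsilyloxy)but-1-yne | C#C[C@H](C)O[Si](C)(C)C(C)(C)C | intermediate
8 | lithium acetylide of 7 | [Li]C#C[C@H](C)O[Si](C)(C)C(C)(C)C | intermediate
9 | (4S,8S)-4,8-bis(tert-butyldimethylsilyloxy)-2-methylnon-1-en-6-yn-5-one | C=C(C)C[C@H](O[Si](C)(C)C(C)(C)C)C(=O)C#C[C@H](C)O[Si](C)(C)C(C)(C)C | intermediate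
10 | (4S,5R,8S)-4,8-bis(tert-butyldimethylsilyloxy)-2-methylnon-1-en-6-yn-5-ol | C=C(C)C[C@H](O[Si](C)(C)C(C)(C)C)[C@H](O)C#C[C@H](C)O[Si](C)(C)C(C)(C)C | intermediate
11 | C7 triethylsilyl ether of 10 | C=C(C)C[C@H](O[Si](C)(C)C(C)(C)C)[C@H](O[Si](CC)(CC)CC)C#C[C@H](C)O[Si](C)(C)C(C)(C)C | intermediate
12 | diquinane enone (C2 ketone, C5=C6, C7–OTES and C8–OTBS cis to C14) | CC(C)(C)[Si](C)(C)O[C@H]1C[C@]2(C)CC(=O)C([C@H](C)O[Si](C)(C)C(C)(C)C)=C2[C@H]1O[Si](CC)(CC)CC | intermediate
13 | C5–C6 epoxy ketone, epoxide cis to C14 | CC(C)(C)[Si](C)(C)O[C@H]1C[C@]2(C)CC(=O)[C@@]3([C@H](C)O[Si](C)(C)C(C)(C)C)O[C@@]23[C@H]1O[Si](CC)(CC)CC | intermediate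
14 | aldol (C6–OH, H5 cis to it, C2 ketone) | CC(C)(C)[Si](C)(C)O[C@H]1C[C@]2(C)CC(=O)[C@H]([C@H](C)O[Si](C)(C)C(C)(C)C)[C@]2(O)[C@H]1O[Si](CC)(CC)CC | intermediate
15 | C6 trimethylsilyl ether of 14 | CC(C)(C)[Si](C)(C)O[C@H]1C[C@]2(C)CC(=O)[C@H]([C@H](C)O[Si](C)(C)C(C)(C)C)[C@]2(O[Si](C)(C)C)[C@H]1O[Si](CC)(CC)CC | intermediate
16 | lithium C1=C2 enolate of 15 | CC(C)(C)[Si](C)(C)O[C@H]1C[C@]2(C)C=C(O[Li])[C@H]([C@H](C)O[Si](C)(C)C(C)(C)C)[C@]2(O[Si](C)(C)C)[C@H]1O[Si](CC)(CC)CC | intermediate
17 | C1-trifluoroacetyl ketone | CC(C)(C)[Si](C)(C)O[C@H]1C[C@]2(C)C(C(=O)C(F)(F)F)C(=O)[C@H]([C@H](C)O[Si](C)(C)C(C)(C)C)[C@]2(O[Si](C)(C)C)[C@H]1O[Si](CC)(CC)CC | intermediate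
18 | C1-diazo C2-ketone | CC(C)(C)[Si](C)(C)O[C@H]1C[C@]2(C)C(=[N+]=[N-])C(=O)[C@H]([C@H](C)O[Si](C)(C)C(C)(C)C)[C@]2(O[Si](C)(C)C)[C@H]1O[Si](CC)(CC)CC | intermediate
19 | cyclobutylidene ketene (C1=C2=O) | CC(C)(C)[Si](C)(C)O[C@H]1C[C@]2(C)C(=C=O)[C@H]([C@H](C)O[Si](C)(C)C(C)(C)C)[C@]2(O[Si](C)(C)C)[C@H]1O[Si](CC)(CC)CC | intermediate
20 | cyclobutane benzyl ester (C1–CO2Bn cis to the C5 arm) | CC(C)(C)[Si](C)(C)O[C@H]1C[C@]2(C)[C@H](C(=O)OCc3ccccc3)[C@H]([C@H](C)O[Si](C)(C)C(C)(C)C)[C@]2(O[Si](C)(C)C)[C@H]1O[Si](CC)(CC)CC | intermediate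
21 | C6,C7-diol | CC(C)(C)[Si](C)(C)O[C@H]1C[C@]2(C)[C@H](C(=O)OCc3ccccc3)[C@H]([C@H](C)O[Si](C)(C)C(C)(C)C)[C@]2(O)[C@H]1O | intermediate
22 | α-ketol (C6–OH, C7 ketone) | CC(C)(C)[Si](C)(C)O[C@H]1C[C@]2(C)[C@H](C(=O)OCc3ccccc3)[C@H]([C@H](C)O[Si](C)(C)C(C)(C)C)[C@]2(O)C1=O | intermediate
23 | tert-butyl 2-(diethoxyphosphoryl)acetate | CCOP(=O)(CC(=O)OC(C)(C)C)OCC | starting material
24 | sodium salt of 23 | CCOP(=O)(OCC)[CH-]C(=O)OC(C)(C)C.[Na+] | intermediate
25 | tert-butyl 3-(benzyloxy)-2-(diethoxyphosphoryl)propanoate (racemic) | CCOP(=O)(OCC)C(COCc1ccccc1)C(=O)OC(C)(C)C | intermediate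
26 | 3-(benzyloxy)-2-(diethoxyphosphoryl)propanoic acid (racemic) | CCOP(=O)(OCC)C(COCc1ccccc1)C(=O)O | intermediate
27 | C6 ester of 22 with acid 26 | CC(C)(C)[Si](C)(C)O[C@H]1C[C@]2(C)[C@H](C(=O)OCc3ccccc3)[C@H]([C@H](C)O[Si](C)(C)C(C)(C)C)[C@]2(OC(=O)C(COCc3ccccc3)P(=O)(OCC)OCC)C1=O | intermediate
28 | butenolide with C13H2OBn and C1–CO2Bn | CC(C)(C)[Si](C)(C)O[C@H]1C[C@]2(C)[C@H](C(=O)OCc4ccccc4)[C@H]([C@H](C)O[Si](C)(C)C(C)(C)C)[C@@]23OC(=O)C(COCc4ccccc4)=C13 | intermediate
29 | C13-hydroxy C2-carboxylic acid | CC(C)(C)[Si](C)(C)O[C@H]1C[C@]2(C)[C@H](C(=O)O)[C@H]([C@H](C)O[Si](C)(C)C(C)(C)C)[C@@]23OC(=O)C(CO)=C13 | intermediate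
30 | C13-acetoxy C2-carboxylic acid | CC(C)(C)[Si](C)(C)O[C@H]1C[C@]2(C)[C@H](C(=O)O)[C@H]([C@H](C)O[Si](C)(C)C(C)(C)C)[C@@]23OC(=O)C(COC(C)=O)=C13 | intermediate
31 | acid chloride of 30 | CC(C)(C)[Si](C)(C)O[C@H]1C[C@]2(C)[C@H](C(=O)Cl)[C@H]([C@H](C)O[Si](C)(C)C(C)(C)C)[C@@]23OC(=O)C(COC(C)=O)=C13 | intermediate
32 | C1 diazoacetyl compound (precursor of the key step) | CC(C)(C)[Si](C)(C)O[C@H]1C[C@]2(C)[C@H](C(=O)C=[N+]=[N-])[C@H]([C@H](C)O[Si](C)(C)C(C)(C)C)[C@@]23OC(=O)C(COC(C)=O)=C13 | intermediate
33 | tetracyclic C2 ketone (product of the key step) | CC(C)(C)[Si](C)(C)O[C@H]1C[C@]2(C)[C@@H]3C(=O)C[C@@](C)(O[Si](C)(C)C(C)(C)C)[C@@H]3[C@@]23OC(=O)C(COC(C)=O)=C13 | intermediate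
34 | C2 endo alcohol | CC(C)(C)[Si](C)(C)O[C@H]1C[C@]2(C)[C@@H]3[C@H](O)C[C@@](C)(O[Si](C)(C)C(C)(C)C)[C@@H]3[C@@]23OC(=O)C(COC(C)=O)=C13 | intermediate
35 | C2 exo acetate | CC(C)(C)[Si](C)(C)O[C@H]1C[C@]2(C)[C@@H]3[C@@H](OC(C)=O)C[C@@](C)(O[Si](C)(C)C(C)(C)C)[C@@H]3[C@@]23OC(=O)C(COC(C)=O)=C13 | intermediate
36 | C4,C8-diol | O[C@H]1C[C@]2(C)[C@@H]3[C@@H](OC(C)=O)C[C@@](C)(O)[C@@H]3[C@@]23OC(=O)C(COC(C)=O)=C13 | intermediate
37 | CNP0210373.1 | C/C=C(\C)C(=O)O[C@H]1C[C@]2(C)[C@@H]3[C@@H](OC(C)=O)C[C@@](C)(O)[C@@H]3[C@@]23OC(=O)C(COC(C)=O)=C13 | target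

**Step count and risks**

Total steps: 27. Longest linear sequence: 24 (steps 1–3, 5–15, 18–27).

Step 13 (Wolff contraction). The enol formed from the ketene may be protonated on the bottom face, which would put the C1 ester trans to the C5 arm and make ring closure impossible. The fallback sets out from 18 and comes back at 20. The photolysis is run as before and the ester is taken on as whatever mixture with the C1-epimeric benzyl ester F1 results. Deprotonation with LiN(i-Pr)2 in THF at −78 °C and trapping with PhSeBr should give the same α-phenylselanyl ester F2 from both epimers. Oxidation with H2O2/pyridine and syn elimination of the selenoxide towards H5, the only β-hydrogen, gives the cyclobutene ester F3. Hydrogenation with H2 and [Ir(cod)(PCy3)(py)]PF6 in CH2Cl2 adds both hydrogens to the exo face, leaves the benzyl ester intact and returns to 20. In this variant C1 and C5 are both set by the hydrogenation.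

Step 23 (C–H insertion). The mono-stabilised carbenoid may be diverted into dimerisation, insertion at C9–H or attack on the silyl ether oxygen instead of insertion at C4–H. The fallback sets out from 30 and comes back at 33. Activation with carbonyldiimidazole and C-acylation of KO2CCH2CO2Bn (MgCl2, Et3N, MeCN) gives the β-keto benzyl ester F4. Diazo transfer with 4-acetamidobenzenesulfonyl azide and Et3N gives the α-diazo-β-keto ester F5. This doubly stabilised carbenoid precursor is less prone to dimerisation and more selective for activated tertiary C–H bonds; with Rh2(OAc)4 it undergoes the same 1,5-insertion into C4–H to give the ring A β-keto ester F6. Hydrogenolysis (H2, Pd/C, EtOAc) with loss of CO2 from the β-keto acid returns to 33.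

Step 25 (Mitsunobu inversion). The oxyphosphonium salt may fail to form at the endo hydroxyl, which points into the fold between rings A and C, or it may eliminate instead of being displaced. The fallback sets out from 34 and comes back at 35. Tf2O/pyridine in CH2Cl2 at −40 °C gives the C2 triflate F7, which is displaced by Bu4NOAc in toluene at 0 °C with inversion.

**Further compounds**

F1 | step 13 | C1-epimeric benzyl ester (ester trans to the C5 arm) | CC(C)(C)[Si](C)(C)O[C@H]1C[C@]2(C)[C@@H](C(=O)OCc3ccccc3)[C@H]([C@H](C)O[Si](C)(C)C(C)(C)C)[C@]2(O[Si](C)(C)C)[C@H]1O[Si](CC)(CC)CC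
F2 | step 13 | α-phenylselanyl ester (SePh on the top face of C1) | CC(C)(C)[Si](C)(C)O[C@H]1C[C@]2(C)[C@]([Se]c3ccccc3)(C(=O)OCc3ccccc3)[C@H]([C@H](C)O[Si](C)(C)C(C)(C)C)[C@]2(O[Si](C)(C)C)[C@H]1O[Si](CC)(CC)CC
F3 | step 13 | cyclobutene ester (C1=C5) | CC(C)(C)[Si](C)(C)O[C@H]1C[C@]2(C)C(C(=O)OCc3ccccc3)=C([C@H](C)O[Si](C)(C)C(C)(C)C)[C@]2(O[Si](C)(C)C)[C@H]1O[Si](CC)(CC)CC
F4 | step 23 | β-keto benzyl ester on C1 | CC(C)(C)[Si](C)(C)O[C@H]1C[C@]2(C)[C@H](C(=O)CC(=O)OCc4ccccc4)[C@H]([C@H](C)O[Si](C)(C)C(C)(C)C)[C@@]23OC(=O)C(COC(C)=O)=C13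
F5 | step 23 | α-diazo-β-keto benzyl ester | CC(C)(C)[Si](C)(C)O[C@H]1C[C@]2(C)[C@H](C(=O)C(=[N+]=[N-])C(=O)OCc4ccccc4)[C@H]([C@H](C)O[Si](C)(C)C(C)(C)C)[C@@]23OC(=O)C(COC(C)=O)=C13
F6 | step 23 | ring A β-keto ester (C3–CO2Bn) | CC(C)(C)[Si](C)(C)O[C@H]1C[C@]2(C)[C@@H]3C(=O)C(C(=O)OCc4ccccc4)[C@@](C)(O[Si](C)(C)C(C)(C)C)[C@@H]3[C@@]23OC(=O)C(COC(C)=O)=C13
F7 | step 25 | C2 endo triflate | CC(C)(C)[Si](C)(C)O[C@H]1C[C@]2(C)[C@@H]3[C@H](OS(=O)(=O)C(F)(F)F)C[C@@](C)(O[Si](C)(C)C(C)(C)C)[C@@H]3[C@@]23OC(=O)C(COC(C)=O)=C13
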